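## Retrosynthetic overview

1. Endgame: Bu4NF desilylation, cross-metathesis of a C19 allyl group with 2-methylbut-3-en-2-ol (side chain C20–C23), and equatorial MeMgBr addition to a C10 ketone.
2. Key step, run late with the finished cyclohexene ring already attached: Me3SiOTf-triggered tandem oxa-/carbacyclisation of an all-R 1,5-diepoxide terminated by a C10=C11 enol silane. It forms the oxepane and then the cyclohexanone in one operation and sets C6 and C11 (C3 and C7 come from the epoxides); two preformed ring systems are never coupled across the C12–C13 bridge.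
3. Cascade substrate: 1,4-hydrosilylation of an enone made by aldol condensation (C11–C12 bond) of diepoxy-geranylacetone (double Shi epoxidation) with a ring aldehyde.
4. Ring aldehyde: 2-methylcyclohexane-1,3-dione, then allylation, CBS desymmetrisation (C18, C19), α-methylation, enol triflate, Suzuki coupling with an ethoxyvinylboronate, hydrolysis.
5. Ring order: cyclohexene (purchased ring), then oxepane, then cyclohexane (the last two in the same flask).

Assumption: atom labels follow squalene-type numbering (oxepane O–C2–C3–C4–C5–C6–C7; cyclohexane C6–C7–C8–C9–C10–C11; bridge C12–C13; cyclohexene C14=C15–C16–C17–C18–C19; side chain C20–C23); (E)-geranylacetone is bought as the pure E isomer; simple reagents are given with SMILES on the reagent line and carry no compound number; TBS = tert-butyldimethylsilyl.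

## Route

Step 1
Reactants: 1 2-methylcyclohexane-1,3-dione
Product: 2 2-allyl-2-methylcyclohexane-1,3-dione
Conditions: allyl bromide, 1 M NaOH (aq), rt
Reagents that add atoms: allyl bromide, C=CCBr
Why: C-alkylation of the stabilised 1,3-dione enolate with allyl bromide gives the quaternary but still achiral 2,2-disubstituted dione, so no stereocentre is created yet.

Step 2
Reactants: 2 2-allyl-2-methylcyclohexane-1,3-dione
Product: 3 (2R,3R)-2-allyl-3-hydroxy-2-methylcyclohexan-1-one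
Conditions: (S)-2-methyl-CBS-oxazaborolidine (0.2 equiv), catecholborane (1.5 equiv), toluene, −78 °C
Reagents that add atoms: none
Why: Corey–Bakshi–Shibata (CBS) reduction desymmetrises the prochiral dione, the (S)-catalyst treating the quaternary carbon as the large group to give the (R)-carbinol while hydride approaches anti to the larger allyl substituent, so that OH is cis to allyl (C18 and C19 of the target), the minor trans-ketol being removed by chromatography.

Step 3
Reactants: 3 (2R,3R)-2-allyl-3-hydroxy-2-methylcyclohexan-1-one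
Product: 4 (2R,3R)-2-allyl-3-(TBS-oxy)-2-methylcyclohexan-1-one
Conditions: TBSCl, imidazole, DMF, rt
Reagents that add atoms: tert-butyldimethylsilyl chloride, CC(C)(C)[Si](C)(C)Cl
Why: Standard silyl ether formation protects the secondary alcohol against the enolate and organometallic steps that follow.

Step 4
Reactants: 4 (2R,3R)-2-allyl-3-(TBS-oxy)-2-methylcyclohexan-1-one
Product: 6 (2R,3R)-2-allyl-3-(TBS-oxy)-2,6-dimethylcyclohexan-1-one (C6 epimers), via lithium enolate 5 (not isolated)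
Conditions: LiN(i-Pr)2, THF, −78 °C; MeI, −78 → 0 °C
Reagents that add atoms: iodomethane, CI
Why: Enolate alkylation is regiospecific because the ketone can enolise only toward C6 (C2 is quaternary), and the C6 configuration is irrelevant since that carbon becomes sp2 in step 5.

Step 5
Reactants: 6 (2R,3R)-2-allyl-3-(TBS-oxy)-2,6-dimethylcyclohexan-1-one
Product: 8 (5R,6R)-6-allyl-5-(TBS-oxy)-2,6-dimethylcyclohex-1-en-1-yl trifluoromethanesulfonate, via potassium enolate 7 (not isolated)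
Conditions: KN(SiMe3)2, THF, −78 °C; PhNTf2, −78 → 0 °C
Reagents that add atoms: N-phenylbis(trifluoromethanesulfonimide), O=S(=O)(N(c1ccccc1)S(=O)(=O)C(F)(F)F)C(F)(F)F
Why: Enol triflate formation by O-sulfonylation of the only possible (tetrasubstituted) enolate fixes the C14=C15 double bond regiospecifically.

Step 6
Reactants: 8 (5R,6R)-6-allyl-5-(TBS-oxy)-2,6-dimethylcyclohex-1-en-1-yl trifluoromethanesulfonate
Product: 9 tert-butyl{[(1R,2S)-2-allyl-3-[(E)-2-ethoxyethenyl]-2,4-dimethylcyclohex-3-en-1-yl]oxy}dimethylsilane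
Conditions: (E)-2-ethoxyvinylboronic acid pinacol ester, Pd(OAc)2 (5 mol %), SPhos (10 mol %), K3PO4, THF/H2O, 60 °C
Reagents that add atoms: (E)-2-ethoxyvinylboronic acid pinacol ester, CCO/C=C/B1OC(C)(C)C(C)(C)O1
Why: Suzuki–Miyaura coupling of the hindered alkenyl triflate under a bulky biarylphosphine ligand proceeds with retention at both sp2 carbons and attaches C13–C12 as a masked aldehyde.

Step 7
Reactants: 9 tert-butyl{[(1R,2S)-2-allyl-3-[(E)-2-ethoxyethenyl]-2,4-dimethylcyclohex-3-en-1-yl]oxy}dimethylsilane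
Product: 10 2-[(5R,6S)-6-allyl-5-(TBS-oxy)-2,6-dimethylcyclohex-1-en-1-yl]acetaldehyde
Conditions: 1 M HCl (aq), THF, 0 °C
Reagents that add atoms: water, O
Why: Mild acid hydrolysis of the enol ether (kinetic protonation at C13) unmasks the β,γ-unsaturated aldehyde, which resists conjugation because the ring alkene is tetrasubstituted and flanked by the quaternary carbon.

Step 8
Reactants: 11 (E)-geranylacetone [(5E)-6,10-dimethylundeca-5,9-dien-2-one]
Product: 12 (5R,6R,9R)-5,6:9,10-diepoxy-6,10-dimethylundecan-2-one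
Conditions: D-fructose-derived Shi ketone (0.3 equiv), KHSO5 (as Oxone, 2KHSO5·KHSO4·K2SO4), K2CO3, Bu4NHSO4, Na2B4O7/Na2EDTA buffer, MeCN–CH2(OMe)2–H2O, 0 °C
Reagents that add atoms: potassium peroxymonosulfate, [K+].[O-]S(=O)(=O)OO
Why: Shi asymmetric epoxidation epoxidises both electron-rich trisubstituted alkenes from the same face through the spiro transition state to give the all-R diepoxide, which fixes C3 and C7 and (after inversion in step 12) C6, while the methyl ketone is untouched.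

Step 9
Reactants: 12 (5R,6R,9R)-5,6:9,10-diepoxy-6,10-dimethylundecan-2-one; 10 2-[(5R,6S)-6-allyl-5-(TBS-oxy)-2,6-dimethylcyclohex-1-en-1-yl]acetaldehyde
Product: 14 (7R,8R,11R)-1-[(5R,6S)-6-allyl-5-(TBS-oxy)-2,6-dimethylcyclohex-1-en-1-yl]-7,8:11,12-diepoxy-2-hydroxy-8,12-dimethyltridecan-4-one (C2 epimers), via lithium enolate 13 (not isolated)
Conditions: LiN(i-Pr)2, THF, −78 °C; then 10, −78 °C
Reagents that add atoms: none
Why: Kinetic deprotonation of the methyl ketone at its methyl group (C11) followed by aldol addition at −78 °C forms the C11–C12 bond and joins the two halves without disturbing the base-stable trisubstituted epoxides, the new carbinol centre being removed in step 10.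

Step 10
Reactants: 14 aldol adduct
Product: 16 (2E,7R,8R,11R)-1-[(5R,6S)-6-allyl-5-(TBS-oxy)-2,6-dimethylcyclohex-1-en-1-yl]-7,8:11,12-diepoxy-8,12-dimethyltridec-2-en-4-one, via mesylate 15 (not isolated)
Conditions: MsCl, Et3N, CH2Cl2, 0 °C → rt
Reagents that add atoms: none
Why: Mesylation and E1cB elimination complete the aldol condensation and give the (E)-enone, placing the double bond at C11=C12 so that the later enol silane is regiodefined.

Step 11
Reactants: 16 (E)-enone
Product: 17 (3Z,7R,8R,11R)-1-[(5R,6S)-6-allyl-5-(TBS-oxy)-2,6-dimethylcyclohex-1-en-1-yl]-4-[(dimethylphenylsilyl)oxy]-7,8:11,12-diepoxy-8,12-dimethyltridec-3-ene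
Conditions: [(Ph3P)CuH]6 (3 mol %), PhMe2SiH (1.5 equiv), toluene, 0 °C → rt
Reagents that add atoms: dimethylphenylsilane, C[SiH](C)c1ccccc1
Why: Copper hydride-catalysed conjugate reduction (1,4-hydrosilylation) converts the enone regiospecifically into the C10=C11 silyl enol ether, mainly the Z isomer through the s-cis enone, while epoxides, unactivated alkenes and the silyl ether are inert.

Step 12
Reactants: 17 diepoxy enol silane
Product: 19 (3R,5aR,6R,9aR)-6-{2-[(5R,6S)-6-allyl-5-(TBS-oxy)-2,6-dimethylcyclohex-1-en-1-yl]ethyl}-3-hydroxy-2,2,5a-trimethyloctahydro-1-benzoxepin-7(2H)-one, via trimethylsilyl ether ketone 18 (not isolated)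
Conditions: Me3SiOTf (1.2 equiv), 2,6-di-tert-butyl-4-methylpyridine, CH2Cl2, −78 °C; then K2CO3, MeOH, rt
Reagents that add atoms: none
Why: In this silyl-triflate-promoted tandem oxa-/carbacyclisation of a 1,5-diepoxide with an enol silane terminator, the silylated terminal epoxide is opened at C2 by the neighbouring epoxide oxygen (C3 retained) and the resulting epoxonium ion is opened at C6 by C11 of the enol silane with inversion (C7 retained) through a chair transition state, giving the trans-fused oxepane–cyclohexanone with the C11 chain equatorial, after which methanolic K2CO3 cleaves the C3 silyl ether and equilibrates C11 to this more stable equatorial epimer.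

Step 13
Reactants: 19 bicyclic hydroxy ketone
Product: 20 (3R,5aR,6R,7S,9aR)-6-{2-[(5R,6S)-6-allyl-5-(TBS-oxy)-2,6-dimethylcyclohex-1-en-1-yl]ethyl}-2,2,5a,7-tetramethyldecahydro-1-benzoxepine-3,7-diol
Conditions: MeMgBr (4 equiv), THF, −78 → 0 °C
Reagents that add atoms: methylmagnesium bromide, C[Mg]Br
Why: Grignard 1,2-addition occurs from the equatorial direction because the axial face of the C10 carbonyl is blocked by the syn-axial C6 methyl group, giving the axial hydroxyl and equatorial methyl (10S) that the target requires.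

Step 14
Reactants: 20 allyl diol
Product: 21 (3R,5aR,6R,7S,9aR)-6-{2-[(5R,6S)-5-(TBS-oxy)-6-[(2E)-4-hydroxy-4-methylpent-2-en-1-yl]-2,6-dimethylcyclohex-1-en-1-yl]ethyl}-2,2,5a,7-tetramethyldecahydro-1-benzoxepine-3,7-diol
Conditions: 2-methylbut-3-en-2-ol (10 equiv), second-generation Grubbs catalyst RuCl2(=CHPh)(H2IMes)(PCy3) (5 mol %), CH2Cl2, 40 °C
Reagents that add atoms: 2-methylbut-3-en-2-ol, C=CC(C)(C)O
Why: Olefin cross-metathesis of the monosubstituted allyl group with excess tertiary allylic alcohol gives the E-disubstituted alkene under thermodynamic control, the tetrasubstituted ring alkene being inert to the ruthenium carbene.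

Step 15
Reactants: 21 mono-TBS ether
Product: 22 (3R,5aR,6R,7S,9aR)-6-{2-[(5R,6S)-5-hydroxy-6-[(2E)-4-hydroxy-4-methylpent-2-en-1-yl]-2,6-dimethylcyclohex-1-en-1-yl]ethyl}-2,2,5a,7-tetramethyldecahydro-1-benzoxepine-3,7-diol
Conditions: Bu4NF, THF, 50 °C
Reagents that add atoms: none
Why: Fluoride-mediated desilylation removes the last protecting group without acid, so the tertiary allylic alcohol and the oxepane survive and the target is released.

## Compound list

1 | 2-methylcyclohexane-1,3-dione | CC1C(=O)CCCC1=O | starting material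
2 | 2-allyl-2-methylcyclohexane-1,3-dione | C=CCC1(C)C(=O)CCCC1=O | intermediate
3 | (2R,3R)-2-allyl-3-hydroxy-2-methylcyclohexan-1-one | O=C1[C@](C)(CC=C)[C@H](O)CCC1 | intermediate
4 | (2R,3R)-2-allyl-3-(TBS-oxy)-2-methylcyclohexan-1-one | O=C1[C@](C)(CC=C)[C@H](O[Si](C)(C)C(C)(C)C)CCC1 | intermediate
5 | lithium (5R,6R)-6-allyl-5-(TBS-oxy)-6-methylcyclohex-1-en-1-olate (lithium enolate of 4, not isolated) | C1=C(O[Li])[C@](C)(CC=C)[C@H](O[Si](C)(C)C(C)(C)C)CC1 | intermediate
6 | (2R,3R)-2-allyl-3-(TBS-oxy)-2,6-dimethylcyclohexan-1-one (C6 epimers) | CC1C(=O)[C@](C)(CC=C)[C@H](O[Si](C)(C)C(C)(C)C)CC1 | intermediate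
7 | potassium (5R,6R)-6-allyl-5-(TBS-oxy)-2,6-dimethylcyclohex-1-en-1-olate (potassium enolate of 6, not isolated) | CC1=C(O[K])[C@](C)(CC=C)[C@H](O[Si](C)(C)C(C)(C)C)CC1 | intermediate
8 | (5R,6R)-6-allyl-5-(TBS-oxy)-2,6-dimethylcyclohex-1-en-1-yl trifluoromethanesulfonate | CC1=C(OS(=O)(=O)C(F)(F)F)[C@](C)(CC=C)[C@H](O[Si](C)(C)C(C)(C)C)CC1 | intermediate
9 | tert-butyl{[(1R,2S)-2-allyl-3-[(E)-2-ethoxyethenyl]-2,4-dimethylcyclohex-3-en-1-yl]oxy}dimethylsilane | CC1=C(/C=C/OCC)[C@](C)(CC=C)[C@H](O[Si](C)(C)C(C)(C)C)CC1 | intermediate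
10 | 2-[(5R,6S)-6-allyl-5-(TBS-oxy)-2,6-dimethylcyclohex-1-en-1-yl]acetaldehyde | CC1=C(CC=O)[C@](C)(CC=C)[C@H](O[Si](C)(C)C(C)(C)C)CC1 | intermediate
11 | (E)-geranylacetone, (5E)-6,10-dimethylundeca-5,9-dien-2-one | CC(=O)CC/C=C(\C)CCC=C(C)C | starting material
12 | (5R,6R,9R)-5,6:9,10-diepoxy-6,10-dimethylundecan-2-one | CC(=O)CC[C@H]1O[C@]1(C)CC[C@H]1OC1(C)C | intermediate
13 | lithium enolate of 12 at the methyl terminus (not isolated) | C=C(O[Li])CC[C@H]1O[C@]1(C)CC[C@H]1OC1(C)C | intermediate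
14 | (7R,8R,11R)-1-[(5R,6S)-6-allyl-5-(TBS-oxy)-2,6-dimethylcyclohex-1-en-1-yl]-7,8:11,12-diepoxy-2-hydroxy-8,12-dimethyltridecan-4-one (C2 epimers) | CC1=C(CC(O)CC(=O)CC[C@H]2O[C@]2(C)CC[C@H]2OC2(C)C)[C@](C)(CC=C)[C@H](O[Si](C)(C)C(C)(C)C)CC1 | intermediate
15 | 2-methanesulfonate of 14 (not isolated) | CC1=C(CC(OS(C)(=O)=O)CC(=O)CC[C@H]2O[C@]2(C)CC[C@H]2OC2(C)C)[C@](C)(CC=C)[C@H](O[Si](C)(C)C(C)(C)C)CC1 | intermediate
16 | (2E,7R,8R,11R)-1-[(5R,6S)-6-allyl-5-(TBS-oxy)-2,6-dimethylcyclohex-1-en-1-yl]-7,8:11,12-diepoxy-8,12-dimethyltridec-2-en-4-one | CC1=C(C/C=C/C(=O)CC[C@H]2O[C@]2(C)CC[C@H]2OC2(C)C)[C@](C)(CC=C)[C@H](O[Si](C)(C)C(C)(C)C)CC1 | intermediate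
17 | (3Z,7R,8R,11R)-1-[(5R,6S)-6-allyl-5-(TBS-oxy)-2,6-dimethylcyclohex-1-en-1-yl]-4-[(dimethylphenylsilyl)oxy]-7,8:11,12-diepoxy-8,12-dimethyltridec-3-ene | CC1=C(CC/C=C(O[Si](C)(C)c2ccccc2)/CC[C@H]3O[C@]3(C)CC[C@H]4OC4(C)C)[C@](C)(CC=C)[C@H](O[Si](C)(C)C(C)(C)C)CC1 | intermediate
18 | (3R,5aR,6R,9aR)-6-{2-[(5R,6S)-6-allyl-5-(TBS-oxy)-2,6-dimethylcyclohex-1-en-1-yl]ethyl}-2,2,5a-trimethyl-3-[(trimethylsilyl)oxy]octahydro-1-benzoxepin-7(2H)-one (not isolated) | CC1=C(CC[C@@H]2[C@@]3(C)CC[C@@H](O[Si](C)(C)C)C(C)(C)O[C@@H]3CCC2=O)[C@](C)(CC=C)[C@H](O[Si](C)(C)C(C)(C)C)CC1 | intermediate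
19 | (3R,5aR,6R,9aR)-6-{2-[(5R,6S)-6-allyl-5-(TBS-oxy)-2,6-dimethylcyclohex-1-en-1-yl]ethyl}-3-hydroxy-2,2,5a-trimethyloctahydro-1-benzoxepin-7(2H)-one | CC1=C(CC[C@@H]2[C@@]3(C)CC[C@@H](O)C(C)(C)O[C@@H]3CCC2=O)[C@](C)(CC=C)[C@H](O[Si](C)(C)C(C)(C)C)CC1 | intermediate
20 | (3R,5aR,6R,7S,9aR)-6-{2-[(5R,6S)-6-allyl-5-(TBS-oxy)-2,6-dimethylcyclohex-1-en-1-yl]ethyl}-2,2,5a,7-tetramethyldecahydro-1-benzoxepine-3,7-diol | CC1=C(CC[C@@H]2[C@@]3(C)CC[C@@H](O)C(C)(C)O[C@@H]3CC[C@]2(C)O)[C@](C)(CC=C)[C@H](O[Si](C)(C)C(C)(C)C)CC1 | intermediate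
21 | (3R,5aR,6R,7S,9aR)-6-{2-[(5R,6S)-5-(TBS-oxy)-6-[(2E)-4-hydroxy-4-methylpent-2-en-1-yl]-2,6-dimethylcyclohex-1-en-1-yl]ethyl}-2,2,5a,7-tetramethyldecahydro-1-benzoxepine-3,7-diol | CC1=C(CC[C@@H]2[C@@]3(C)CC[C@@H](O)C(C)(C)O[C@@H]3CC[C@]2(C)O)[C@](C)(C/C=C/C(C)(C)O)[C@H](O[Si](C)(C)C(C)(C)C)CC1 | intermediate
22 | (3R,5aR,6R,7S,9aR)-6-{2-[(5R,6S)-5-hydroxy-6-[(2E)-4-hydroxy-4-methylpent-2-en-1-yl]-2,6-dimethylcyclohex-1-en-1-yl]ethyl}-2,2,5a,7-tetramethyldecahydro-1-benzoxepine-3,7-diol | CC1=C(CC[C@@H]2[C@@]3(C)CC[C@@H](O)C(C)(C)O[C@@H]3CC[C@]2(C)O)[C@](C)(C/C=C/C(C)(C)O)[C@H](O)CC1 | target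

## Step count and risks

Total steps: 15. Longest linear sequence: 14 (steps 1–7, then 9–15, from 2-methylcyclohexane-1,3-dione); step 8 is the one-step side branch.

**Step 12 (tandem oxa-/carbacyclisation with the right-hand ring present).** Direct attack of the enol silane on a silylated internal epoxide, or interference by the electron-rich ring alkene, could undercut the epoxonium pathway. The fallback runs the same reaction type on a substrate without the right-hand ring and then joins the two ring systems by sp2–sp3 cross-electrophile coupling; it sets out from 12 and returns at 20. Enolate 13 of ketone 12 is added to (tert-butyldiphenylsilyloxy)acetaldehyde to give the β-hydroxy ketone F1. F1 is converted with MsCl/Et3N through its mesylate F2 into the (E)-enone F3. Copper hydride-catalysed 1,4-hydrosilylation ([(Ph3P)CuH]6, PhMe2SiH) gives the enol silane F4. Me3SiOTf/2,6-di-tert-butyl-4-methylpyridine followed by K2CO3/MeOH gives, through the C3 trimethylsilyl ether F5, the bicyclic hydroxy ketone F6. MeMgBr gives the tertiary carbinol F7, Bu4NF frees the primary alcohol to give triol F8, and I2/PPh3/imidazole converts it into the primary iodide F9. Nickel-catalysed reductive coupling of F9 with triflate 8 (NiBr2(dme), 4,4'-di-tert-butyl-2,2'-bipyridine, zinc powder, DMA) forms the C13–C14 bond and gives 20.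

**Step 2 (CBS desymmetrisation).** The allyl/methyl discrimination that decides which carbonyl is reduced may be modest, and the sense of induction rests on the standard model. The fallback replaces asymmetric catalysis by resolution; it sets out from 2 and returns at 3. NaBH4 (MeOH/CH2Cl2, −78 °C) reduces 2 to the racemic cis-ketol F10 (OH cis to allyl), separated from the trans isomer by chromatography. Amano lipase PS with vinyl acetate acylates the (3R)-enantiomer selectively to give the acetate F11, which is separated from the unreacted (2S,3S)-alcohol. Methanolysis of F11 (K2CO3, MeOH) gives 3.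

**Step 9 (aldol union).** Aldehyde 10 has activated α-hydrogens and may be enolised by the lithium enolate instead of adding, and the kinetic enolate may contain some internal regioisomer. The fallback replaces aldol addition/dehydration by a Horner–Wadsworth–Emmons olefination under weakly basic conditions; it sets out from 12 (aldehyde 10 unchanged) and returns at 16. Enolate 13 is C-phosphinylated with diethyl chlorophosphite to the β-keto phosphonite F12, which is oxidised in air to the β-keto phosphonate F13. Reaction of F13 with 10 (LiCl, DBU, MeCN, rt) gives the (E)-enone 16 directly.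

## Further compounds

F1 | step 12 | (7R,8R,11R)-1-[(tert-butyldiphenylsilyl)oxy]-7,8:11,12-diepoxy-2-hydroxy-8,12-dimethyltridecan-4-one (C2 epimers) | CC(C)(C)[Si](OCC(O)CC(=O)CC[C@H]1O[C@]1(C)CC[C@H]1OC1(C)C)(c1ccccc1)c1ccccc1
F2 | step 12 | 2-methanesulfonate of F1 | CC(C)(C)[Si](OCC(OS(C)(=O)=O)CC(=O)CC[C@H]1O[C@]1(C)CC[C@H]1OC1(C)C)(c1ccccc1)c1ccccc1
F3 | step 12 | (2E,7R,8R,11R)-1-[(tert-butyldiphenylsilyl)oxy]-7,8:11,12-diepoxy-8,12-dimethyltridec-2-en-4-one | CC(C)(C)[Si](OC/C=C/C(=O)CC[C@H]1O[C@]1(C)CC[C@H]1OC1(C)C)(c1ccccc1)c1ccccc1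
F4 | step 12 | (3Z,7R,8R,11R)-1-[(tert-butyldiphenylsilyl)oxy]-4-[(dimethylphenylsilyl)oxy]-7,8:11,12-diepoxy-8,12-dimethyltridec-3-ene | CC(C)(C)[Si](OCC/C=C(O[Si](C)(C)c1ccccc1)/CC[C@H]1O[C@]1(C)CC[C@H]1OC1(C)C)(c1ccccc1)c1ccccc1
F5 | step 12 | (3R,5aR,6R,9aR)-6-{2-[(tert-butyldiphenylsilyl)oxy]ethyl}-2,2,5a-trimethyl-3-[(trimethylsilyl)oxy]octahydro-1-benzoxepin-7(2H)-one | CC(C)(C)[Si](OCC[C@@H]1[C@@]2(C)CC[C@@H](O[Si](C)(C)C)C(C)(C)O[C@@H]2CCC1=O)(c1ccccc1)c1ccccc1
F6 | step 12 | (3R,5aR,6R,9aR)-6-{2-[(tert-butyldiphenylsilyl)oxy]ethyl}-3-hydroxy-2,2,5a-trimethyloctahydro-1-benzoxepin-7(2H)-one | CC(C)(C)[Si](OCC[C@@H]1[C@@]2(C)CC[C@@H](O)C(C)(C)O[C@@H]2CCC1=O)(c1ccccc1)c1ccccc1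
F7 | step 12 | (3R,5aR,6R,7S,9aR)-6-{2-[(tert-butyldiphenylsilyl)oxy]ethyl}-2,2,5a,7-tetramethyldecahydro-1-benzoxepine-3,7-diol | CC(C)(C)[Si](OCC[C@@H]1[C@@]2(C)CC[C@@H](O)C(C)(C)O[C@@H]2CC[C@]1(C)O)(c1ccccc1)c1ccccc1
F8 | step 12 | (3R,5aR,6R,7S,9aR)-6-(2-hydroxyethyl)-2,2,5a,7-tetramethyldecahydro-1-benzoxepine-3,7-diol | OCC[C@@H]1[C@@]2(C)CC[C@@H](O)C(C)(C)O[C@@H]2CC[C@]1(C)O
F9 | step 12 | (3R,5aR,6R,7S,9aR)-6-(2-iodoethyl)-2,2,5a,7-tetramethyldecahydro-1-benzoxepine-3,7-diol | ICC[C@@H]1[C@@]2(C)CC[C@@H](O)C(C)(C)O[C@@H]2CC[C@]1(C)O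
F10 | step 2 | racemic cis-2-allyl-3-hydroxy-2-methylcyclohexan-1-one (OH cis to allyl; racemate, relative configuration shown) | O=C1[C@](C)(CC=C)[C@H](O)CCC1
F11 | step 2 | (1R,2R)-2-allyl-2-methyl-3-oxocyclohexyl acetate | O=C1[C@](C)(CC=C)[C@H](OC(C)=O)CCC1
F12 | step 9 | diethyl [(5R,6R,9R)-5,6:9,10-diepoxy-6,10-dimethyl-2-oxoundecyl]phosphonite | CCOP(OCC)CC(=O)CC[C@H]1O[C@]1(C)CC[C@H]1OC1(C)C
F13 | step 9 | diethyl [(5R,6R,9R)-5,6:9,10-diepoxy-6,10-dimethyl-2-oxoundecyl]phosphonate | CCOP(=O)(OCC)CC(=O)CC[C@H]1O[C@]1(C)CC[C@H]1OC1(C)C
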